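**Retrosynthetic overview**

1. Germacrane numbering is used (ring C1–C10, lactone C11–C13, formyl C14, hydroxymethyl C15). The target is a ten-membered carbocycle cis-fused at C6/C7 to an α-methylene-γ-lactone (O–C6–C7–C11–C12), with 6S,7R,8S configuration.
2. Key disconnection C1–C2. C1 is an sp2 CH flanked by the plain methylene C2 and by C10, which carries two one-carbon arms (C1 and C14). C1 can therefore be the formyl carbon of a 2-substituted acrolein (C10=C14H2) and C2 a primary alkylchromium made by decarboxylation of an acid one carbon longer; 1,3-transposition/oxidation then gives the C1=C10–C14HO enal, whose geometry (CHO trans to C2, ring-cis) is the thermodynamic one.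
3. Seco-acid ⇐ lactone (O6–C12) ⇐ Evans–Tishchenko reduction (sets C6, leaves the isovalerate on O8) ⇐ Paterson syn-aldol (sets C7 and C8) of a dienone with 4,4-dimethoxybutanal (C8, C9, C10, C1).
4. Dienone ⇐ Barbier 2-(methoxycarbonyl)allylation/oxidation of an (E)-enal whose C4=C5 geometry comes from hydroxyl-directed trans-hydroalumination/iodination of but-2-yne-1,4-diol and a Negishi coupling.
5. Ring order: γ-lactone first (step 10), ten-membered carbocycle second (step 14); C14 enters by α-methylenation (step 12), the enal and the free C15 hydroxyl follow in steps 15 and 16.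

Key step: step 14

Assumption: Z-enol diisopinocampheylborinates made with (−)-Ipc2BOTf [from (+)-α-pinene] add to the si face of aldehydes; the (+)-reagent is therefore specified for the re-face addition needed at C8.

**Route**

Step 1
Reactants: 1 but-2-yne-1,4-diol
Product: 2 4-(tert-butyldimethylsilyloxy)but-2-yn-1-ol
Conditions: TBSCl (1 equiv), imidazole, 1 (3 equiv), DMF/THF, 0 °C
Reagents that add atoms: tert-butyldimethylsilyl chloride, CC(C)(C)[Si](C)(C)Cl
Why: Silyl ether formation as a statistical monoprotection of the symmetric diol used in excess; no stereocentre is formed.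

Step 2
Reactants: 2 4-(tert-butyldimethylsilyloxy)but-2-yn-1-ol
Product: 4 (Z)-4-(tert-butyldimethylsilyloxy)-3-iodobut-2-en-1-ol, via cyclic vinylalanate 3 (not isolated)
Conditions: NaAlH2(OCH2CH2OMe)2 (Red-Al), THF, 0 °C; EtOAc; then I2, −78 to 0 °C
Reagents that add atoms: iodine, II
Why: Hydroxyl-directed trans-hydroalumination of the propargylic alcohol places aluminium on C4 cis to the carbinol carbon C6, and iodinolysis with retention should give the (Z)-iodide that fixes the later C4=C5 geometry.

Step 3
Reactants: 4 (Z)-4-(tert-butyldimethylsilyloxy)-3-iodobut-2-en-1-ol; 5 (3-tert-butoxy-3-oxopropyl)zinc bromide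
Product: 6 tert-butyl (E)-4-[(tert-butyldimethylsilyloxy)methyl]-6-hydroxyhex-4-enoate
Conditions: Pd(PPh3)4 (5 mol %), 5 (2.5 equiv), THF, 45 °C
Reagents that add atoms: none
Why: Negishi coupling of the alkenyl iodide with the zinc homoenolate proceeds with retention of alkene geometry (C3 cis to C6) and tolerates the free hydroxyl and the ester.

Step 4
Reactants: 6 tert-butyl (E)-4-[(tert-butyldimethylsilyloxy)methyl]-6-hydroxyhex-4-enoate
Product: 7 tert-butyl (E)-4-[(tert-butyldimethylsilyloxy)methyl]-6-oxohex-4-enoate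
Conditions: MnO2, CH2Cl2, 23 °C
Reagents that add atoms: none
Why: Allylic alcohol oxidation with MnO2 should give the enal without touching the silyl ether, the ester or the alkene geometry.

Step 5
Reactants: 7 tert-butyl (E)-4-[(tert-butyldimethylsilyloxy)methyl]-6-oxohex-4-enoate; 8 methyl 2-(bromomethyl)acrylate
Product: 10 1-tert-butyl 9-methyl (E)-4-[(tert-butyldimethylsilyloxy)methyl]-6-hydroxy-8-methylidenenon-4-enedioate (racemic at C6), via allylzinc bromide 9 (not isolated)
Conditions: Zn dust, THF/sat. aq. NH4Cl, 0 °C to 23 °C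
Reagents that add atoms: none
Why: Barbier-type 2-(alkoxycarbonyl)allylation adds 1,2 to the enal and brings in C7, C11, C12 and C13; the carbinol centre is left racemic because the next step oxidises it.

Step 6
Reactants: 10 1-tert-butyl 9-methyl (E)-4-[(tert-butyldimethylsilyloxy)methyl]-6-hydroxy-8-methylidenenon-4-enedioate
Product: 11 1-tert-butyl 9-methyl (E)-4-[(tert-butyldimethylsilyloxy)methyl]-8-methylidene-6-oxonon-4-enedioate
Conditions: Dess–Martin periodinane, NaHCO3, CH2Cl2, 0 °C
Reagents that add atoms: none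
Why: Dess–Martin oxidation under bicarbonate buffer should give the ketone quickly and without moving the skipped C11=C13 alkene into conjugation.

Step 7
Reactants: 12 methyl 4,4-dimethoxybutanoate
Product: 13 4,4-dimethoxybutanal
Conditions: i-Bu2AlH (1.05 equiv), CH2Cl2, −78 °C; aq. Rochelle salt
Reagents that add atoms: none
Why: Partial reduction of the ester with i-Bu2AlH at low temperature stops at the aldehyde through the stable tetrahedral aluminate; the acetal is inert.

Step 8
Reactants: 11 1-tert-butyl 9-methyl (E)-4-[(tert-butyldimethylsilyloxy)methyl]-8-methylidene-6-oxonon-4-enedioate; 13 4,4-dimethoxybutanal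
Product: 16 1-tert-butyl 9-methyl (4E,7R)-4-[(tert-butyldimethylsilyloxy)methyl]-7-[(1S)-1-hydroxy-4,4-dimethoxybutyl]-8-methylidene-6-oxonon-4-enedioate, via Z-enolborinate 14 (not isolated), via boron aldolate 15 (not isolated)
Conditions: (+)-Ipc2BOTf [from (−)-α-pinene], i-Pr2NEt, CH2Cl2, −78 °C; 13, −78 to −20 °C; then MeOH, pH 7 buffer, 30% H2O2, 0 °C
Reagents that add atoms: none
Why: Paterson boron aldol: the triflate and hindered amine enolise the doubly activated C7 methylene to the Z-enolborinate, whose chair (Zimmerman–Traxler) transition state gives the 7,8-syn adduct, while the isopinocampheyl ligands direct addition to the re face of 13 and so should set 7R,8S.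

Step 9
Reactants: 16 the (7R,8S)-β-hydroxy ketone of step 8; 17 3-methylbutanal
Product: 19 1-tert-butyl 9-methyl (4E,6S,7S)-4-[(tert-butyldimethylsilyloxy)methyl]-7-[(1S)-4,4-dimethoxy-1-(3-methylbutanoyloxy)butyl]-6-hydroxy-8-methylidenenon-4-enedioate, via C8 hemiacetal 18 (not isolated)
Conditions: SmI2 (0.3 equiv), 17 (6 equiv), THF, −10 °C
Reagents that add atoms: none
Why: Evans–Tishchenko reduction: the samarium-bound C8 hemiacetal delivers its hydride intramolecularly to the C6 ketone through a chair-like transition state, which should give the 6,8-anti (6S) carbinol and leave the isovaleryl group on O8.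

Step 10
Reactants: 19 the anti-diol monoester of step 9
Product: 20 tert-butyl (E)-4-[(tert-butyldimethylsilyloxy)methyl]-5-{(2S,3R)-3-[(1S)-4,4-dimethoxy-1-(3-methylbutanoyloxy)butyl]-4-methylidene-5-oxooxolan-2-yl}pent-4-enoate
Conditions: camphorsulfonic acid (10 mol %), CH2Cl2, 23 °C
Reagents that add atoms: none
Why: Acid-catalysed lactonisation (intramolecular transesterification) of the free C6 hydroxyl onto the acrylate ester closes the five-membered cis-lactone; O8 is blocked, and the 6,7-cis relation follows from the centres already set.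

Step 11
Reactants: 20 the cis-lactone of step 10
Product: 21 (E)-4-[(tert-butyldimethylsilyloxy)methyl]-5-{(2S,3R)-3-[(1S)-1-(3-methylbutanoyloxy)-4-oxobutyl]-4-methylidene-5-oxooxolan-2-yl}pent-4-enoic acid
Conditions: 85% aq. H3PO4, toluene, 23 °C
Reagents that add atoms: water, O
Why: Acid hydrolysis of the dimethyl acetal and acidolysis of the tert-butyl ester under aqueous phosphoric acid, conditions under which silyl ethers, the lactone and the isovalerate should survive.

Step 12
Reactants: 21 the aldehyde acid of step 11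
Product: 22 (E)-4-[(tert-butyldimethylsilyloxy)methyl]-5-{(2S,3R)-3-[(1S)-3-formyl-1-(3-methylbutanoyloxy)but-3-enyl]-4-methylidene-5-oxooxolan-2-yl}pent-4-enoic acid
Conditions: 37% aq. CH2O, pyrrolidine (10 mol %), propionic acid (10 mol %), i-PrOH, 45 °C
Reagents that add atoms: formaldehyde, C=O
Why: Organocatalytic α-methylenation of the aldehyde (Mannich condensation–elimination) installs C14 as a methylene on C10 and makes the 2-substituted acrolein.

Step 13
Reactants: 22 the acrolein acid of step 12
Product: 23 1,3-dioxoisoindolin-2-yl ester of 22 (redox-active ester)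
Conditions: N-hydroxyphthalimide, N,N'-diisopropylcarbodiimide, DMAP (5 mol %), CH2Cl2, 0 to 23 °C
Reagents that add atoms: N-hydroxyphthalimide, O=C1c2ccccc2C(=O)N1O
Why: Steglich-type carbodiimide esterification of the carboxylic acid; no stereocentre is touched.

Step 14
Reactants: 23 the redox-active ester of step 13
Product: 25 (3aR,4S,10E,11aS)-10-[(tert-butyldimethylsilyloxy)methyl]-7-hydroxy-3,6-dimethylidene-2-oxo-2,3,3a,4,5,6,7,8,9,11a-decahydrocyclodeca[b]furan-4-yl 3-methylbutanoate (both epimers at the carbinol C1), via alkylchromium dichloride 24 (not isolated)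
Conditions: CrCl2 (8 equiv), DMF/THF (1:1), 25 °C, 23 added by syringe pump over 12 h (final 1 mM); aq. NH4Cl
Reagents that add atoms: none
Why: Proposed new method: CrCl2 reduces the N-acyloxyphthalimide by single-electron transfer, loss of CO2 and phthalimide anion gives the primary C2 radical, a second divalent chromium captures it as a persistent, non-basic alkylchromium (trivalent chromium), and this adds 1,2 to the tethered formyl carbon C1 through a chromium-bridged transition state; the closest known reactions are the intermolecular chromium-mediated decarboxylative addition of redox-active esters to aldehydes and the Nozaki–Hiyama–Kishi closures of ten-membered germacrane rings. The ten-membered carbocycle closes in a 10-exo-trig mode, the C1=O bond lying outside the new ring. The only new stereocentre, the C1 carbinol, is not controlled and need not be, because step 15 removes it. The step needs chemoselectivity for the aldehyde (1,2 over 1,4, and over the α-methylene lactone and the ester carbonyls) and cyclisation over oligomerisation: alkylchromium reagents add only to aldehydes, fast radical capture by excess CrCl2 suppresses conjugate-addition pathways, and slow addition at high dilution together with two turn elements (the ring-cis C4=C5 alkene and the cis-fused lactone, which hold both chains on one side) should favour ring closure.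

Step 15
Reactants: 25 the macrocyclic allylic alcohol of step 14
Product: 27 (3aR,4S,6E,10E,11aS)-10-[(tert-butyldimethylsilyloxy)methyl]-6-formyl-3-methylidene-2-oxo-2,3,3a,4,5,8,9,11a-octahydrocyclodeca[b]furan-4-yl 3-methylbutanoate, via primary allylic alcohol 26 (not isolated)
Conditions: Ph3SiOReO3 (5 mol %), CH2Cl2, 0 °C; then TEMPO (10 mol %), PhI(OAc)2, 23 °C
Reagents that add atoms: none
Why: Rhenium-oxo catalysed 1,3-transposition equilibrates the secondary alcohol with the primary alcohol bearing the trisubstituted C1=C10 alkene, and TEMPO/PhI(OAc)2 oxidation, selective for primary alcohols, drains the equilibrium to the enal, expected as the thermodynamically preferred isomer with CHO trans to C2 (ring-cis).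

Step 16
Reactants: 27 the silyl-protected enal of step 15
Product: 28 (3aR,4S,6E,10E,11aS)-6-formyl-10-(hydroxymethyl)-3-methylidene-2-oxo-2,3,3a,4,5,8,9,11a-octahydrocyclodeca[b]furan-4-yl 3-methylbutanoate (target)
Conditions: HF·pyridine, pyridine/THF, 0 to 23 °C
Reagents that add atoms: none
Why: Fluoride-mediated cleavage of the primary allylic silyl ether under buffered conditions that should leave the enal, the α-methylene lactone and the isovalerate intact.

**Compound list**

1 | but-2-yne-1,4-diol | OCC#CCO | starting material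
2 | 4-(tert-butyldimethylsilyloxy)but-2-yn-1-ol | OCC#CCO[Si](C)(C)C(C)(C)C | intermediate
3 | cyclic vinylalanate (sodium salt; Al on C4, O-bound to C6 oxygen) | [Na+].COCCO[Al-]1(OCCOC)OCC=C1CO[Si](C)(C)C(C)(C)C | intermediate
4 | (Z)-4-(tert-butyldimethylsilyloxy)-3-iodobut-2-en-1-ol | OC/C=C(\I)CO[Si](C)(C)C(C)(C)C | intermediate
5 | (3-tert-butoxy-3-oxopropyl)zinc bromide | CC(C)(C)OC(=O)CC[Zn]Br | starting material
6 | tert-butyl (E)-4-[(tert-butyldimethylsilyloxy)methyl]-6-hydroxyhex-4-enoate | OC/C=C(\CCC(=O)OC(C)(C)C)CO[Si](C)(C)C(C)(C)C | intermediate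
7 | tert-butyl (E)-4-[(tert-butyldimethylsilyloxy)methyl]-6-oxohex-4-enoate | O=C/C=C(\CCC(=O)OC(C)(C)C)CO[Si](C)(C)C(C)(C)C | intermediate
8 | methyl 2-(bromomethyl)acrylate | COC(=O)C(=C)CBr | starting material
9 | [2-(methoxycarbonyl)allyl]zinc bromide | COC(=O)C(=C)C[Zn]Br | intermediate
10 | 1-tert-butyl 9-methyl (E)-4-[(tert-butyldimethylsilyloxy)methyl]-6-hydroxy-8-methylidenenon-4-enedioate (racemic) | COC(=O)C(=C)CC(O)/C=C(\CCC(=O)OC(C)(C)C)CO[Si](C)(C)C(C)(C)C | intermediate
11 | 1-tert-butyl 9-methyl (E)-4-[(tert-butyldimethylsilyloxy)methyl]-8-methylidene-6-oxonon-4-enedioate | COC(=O)C(=C)CC(=O)/C=C(\CCC(=O)OC(C)(C)C)CO[Si](C)(C)C(C)(C)C | intermediate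
12 | methyl 4,4-dimethoxybutanoate | COC(=O)CCC(OC)OC | starting material
13 | 4,4-dimethoxybutanal | O=CCCC(OC)OC | intermediate
14 | Z-enol diisopinocampheylborinate of 11 (O–B on C6, C6=C7) | COC(=O)C(=C)/C=C(\OB([C@H]1C[C@H]2C[C@@H]([C@@H]1C)C2(C)C)[C@H]1C[C@H]2C[C@@H]([C@@H]1C)C2(C)C)/C=C(\CCC(=O)OC(C)(C)C)CO[Si](C)(C)C(C)(C)C | intermediate
15 | O8-diisopinocampheylboryl aldolate of 16 | COC(=O)C(=C)[C@H]([C@@H](OB([C@H]1C[C@H]2C[C@@H]([C@@H]1C)C2(C)C)[C@H]1C[C@H]2C[C@@H]([C@@H]1C)C2(C)C)CCC(OC)OC)C(=O)/C=C(\CCC(=O)OC(C)(C)C)CO[Si](C)(C)C(C)(C)C | intermediate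
16 | 1-tert-butyl 9-methyl (4E,7R)-4-[(tert-butyldimethylsilyloxy)methyl]-7-[(1S)-1-hydroxy-4,4-dimethoxybutyl]-8-methylidene-6-oxonon-4-enedioate | COC(=O)C(=C)[C@H]([C@@H](O)CCC(OC)OC)C(=O)/C=C(\CCC(=O)OC(C)(C)C)CO[Si](C)(C)C(C)(C)C | intermediate
17 | 3-methylbutanal | CC(C)CC=O | starting material
18 | C8 hemiacetal of 16 with 3-methylbutanal (samarium-bound in the flask) | COC(=O)C(=C)[C@H]([C@@H](OC(O)CC(C)C)CCC(OC)OC)C(=O)/C=C(\CCC(=O)OC(C)(C)C)CO[Si](C)(C)C(C)(C)C | intermediate
19 | 1-tert-butyl 9-methyl (4E,6S,7S)-4-[(tert-butyldimethylsilyloxy)methyl]-7-[(1S)-4,4-dimethoxy-1-(3-methylbutanoyloxy)butyl]-6-hydroxy-8-methylidenenon-4-enedioate | COC(=O)C(=C)[C@H]([C@@H](OC(=O)CC(C)C)CCC(OC)OC)[C@@H](O)/C=C(\CCC(=O)OC(C)(C)C)CO[Si](C)(C)C(C)(C)C | intermediate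
20 | tert-butyl (E)-4-[(tert-butyldimethylsilyloxy)methyl]-5-{(2S,3R)-3-[(1S)-4,4-dimethoxy-1-(3-methylbutanoyloxy)butyl]-4-methylidene-5-oxooxolan-2-yl}pent-4-enoate | C=C1C(=O)O[C@@H](/C=C(\CCC(=O)OC(C)(C)C)CO[Si](C)(C)C(C)(C)C)[C@H]1[C@@H](OC(=O)CC(C)C)CCC(OC)OC | intermediate
21 | (E)-4-[(tert-butyldimethylsilyloxy)methyl]-5-{(2S,3R)-3-[(1S)-1-(3-methylbutanoyloxy)-4-oxobutyl]-4-methylidene-5-oxooxolan-2-yl}pent-4-enoic acid | C=C1C(=O)O[C@@H](/C=C(\CCC(=O)O)CO[Si](C)(C)C(C)(C)C)[C@H]1[C@@H](OC(=O)CC(C)C)CCC=O | intermediate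
22 | (E)-4-[(tert-butyldimethylsilyloxy)methyl]-5-{(2S,3R)-3-[(1S)-3-formyl-1-(3-methylbutanoyloxy)but-3-enyl]-4-methylidene-5-oxooxolan-2-yl}pent-4-enoic acid | C=C1C(=O)O[C@@H](/C=C(\CCC(=O)O)CO[Si](C)(C)C(C)(C)C)[C@H]1[C@@H](OC(=O)CC(C)C)CC(=C)C=O | intermediate
23 | 1,3-dioxoisoindolin-2-yl ester of 22 | C=C1C(=O)O[C@@H](/C=C(\CCC(=O)ON2C(=O)c3ccccc3C2=O)CO[Si](C)(C)C(C)(C)C)[C@H]1[C@@H](OC(=O)CC(C)C)CC(=C)C=O | intermediate
24 | C2 alkylchromium dichloride (trivalent chromium) formed from 23 by loss of CO2 and phthalimide | C=C1C(=O)O[C@@H](/C=C(\CC[Cr](Cl)Cl)CO[Si](C)(C)C(C)(C)C)[C@H]1[C@@H](OC(=O)CC(C)C)CC(=C)C=O | intermediate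
25 | (3aR,4S,10E,11aS)-10-[(tert-butyldimethylsilyloxy)methyl]-7-hydroxy-3,6-dimethylidene-2-oxo-2,3,3a,4,5,6,7,8,9,11a-decahydrocyclodeca[b]furan-4-yl 3-methylbutanoate (carbinol epimers) | C=C1C(=O)O[C@H]2/C=C(/CO[Si](C)(C)C(C)(C)C)CCC(O)C(=C)C[C@H](OC(=O)CC(C)C)[C@@H]12 | intermediate
26 | (3aR,4S,6E,10E,11aS)-10-[(tert-butyldimethylsilyloxy)methyl]-6-(hydroxymethyl)-3-methylidene-2-oxo-2,3,3a,4,5,8,9,11a-octahydrocyclodeca[b]furan-4-yl 3-methylbutanoate | C=C1C(=O)O[C@H]2/C=C(/CO[Si](C)(C)C(C)(C)C)CC/C=C(/CO)C[C@H](OC(=O)CC(C)C)[C@@H]12 | intermediate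
27 | (3aR,4S,6E,10E,11aS)-10-[(tert-butyldimethylsilyloxy)methyl]-6-formyl-3-methylidene-2-oxo-2,3,3a,4,5,8,9,11a-octahydrocyclodeca[b]furan-4-yl 3-methylbutanoate | C=C1C(=O)O[C@H]2/C=C(/CO[Si](C)(C)C(C)(C)C)CC/C=C(/C=O)C[C@H](OC(=O)CC(C)C)[C@@H]12 | intermediate
28 | (3aR,4S,6E,10E,11aS)-6-formyl-10-(hydroxymethyl)-3-methylidene-2-oxo-2,3,3a,4,5,8,9,11a-octahydrocyclodeca[b]furan-4-yl 3-methylbutanoate | C=C1C(=O)O[C@H]2/C=C(/CO)CC/C=C(/C=O)C[C@H](OC(=O)CC(C)C)[C@@H]12 | target

**Step count and risks**

Total step count: 16. Longest linear sequence: 15 steps (steps 1–6 and 8–16; step 7 is a one-step branch).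

Steps most likely to fail:

1. Step 14 (Proposed new method). The medium-ring closure may be too slow, so that the alkylchromium is protonated or the substrate oligomerises before C1–C2 forms. Fallback, setting out from 23 and returning at 27: the ring would be closed as a decarboxylative Giese cyclisation (Ru(bpy)3Cl2, Hantzsch ester, i-Pr2NEt, blue light, high dilution). The C2 radical adds to the methylene terminus of the acrolein, which thereby becomes C1 while the formyl carbon becomes C14, and should give the saturated 6-formyl macrocycle F1. IBX dehydrogenation of this aldehyde (DMSO/toluene, 70 °C) toward the unhindered C1 methylene should then give 27 directly, so that 25 and step 15 are bypassed.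

2. Step 8. The reagent-controlled aldol may give poor enantio- or diastereoselectivity, or the opposite facial sense, because the ketone carries a larger α-substituent than the ethyl ketones for which the reagent is best. Fallback, setting out from 11 and 12 and returning at 16: ester 12 would be saponified (LiOH, aq. THF) to 4,4-dimethoxybutanoic acid F2 and converted (1H-benzotriazole, SOCl2) to the acylbenzotriazole F3. Soft-enolisation C-acylation of 11 (MgBr2·OEt2, i-Pr2NEt, CH2Cl2) should give the 1,3-diketone F4, in which C7 is configurationally labile. Reduction of the aliphatic C8 ketone by an NADPH-dependent ketoreductase (alcohol dehydrogenase class, glucose/glucose dehydrogenase recycling) under dynamic kinetic resolution, with the enzyme chosen from a panel for the (7R,8S)-syn ketol, should then give 16.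

3. Step 15. The transposition equilibrium may be incomplete, the secondary alcohol may be over-oxidised to the methylene ketone, or the wrong alkene geometry may be carried into the enal. Fallback, setting out from 25 and returning at 27: SN2′ bromination (PPh3, CBr4, CH2Cl2, 0 °C) should give the primary allylic bromide F5 with the trisubstituted ring alkene. Kornblum-type oxidation with N-methylmorpholine N-oxide (MeCN, 23 °C) should then give 27, any isomer with CHO cis to C2 being equilibrated to the stable one with a trace of iodine.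

Further compounds
F1 | step 14 | (3aR,4S,10E,11aS)-10-[(tert-butyldimethylsilyloxy)methyl]-6-formyl-3-methylidene-2-oxo-2,3,3a,4,5,6,7,8,9,11a-decahydrocyclodeca[b]furan-4-yl 3-methylbutanoate (C6 epimers) | C=C1C(=O)O[C@H]2/C=C(/CO[Si](C)(C)C(C)(C)C)CCCC(C=O)C[C@H](OC(=O)CC(C)C)[C@@H]12
F2 | step 8 | 4,4-dimethoxybutanoic acid | COC(CCC(=O)O)OC
F3 | step 8 | 1-(1H-benzotriazol-1-yl)-4,4-dimethoxybutan-1-one | COC(CCC(=O)n1nnc2ccccc12)OC
F4 | step 8 | 1-tert-butyl 9-methyl (E)-4-[(tert-butyldimethylsilyloxy)methyl]-7-(4,4-dimethoxybutanoyl)-8-methylidene-6-oxonon-4-enedioate | COC(=O)C(=C)C(C(=O)CCC(OC)OC)C(=O)/C=C(\CCC(=O)OC(C)(C)C)CO[Si](C)(C)C(C)(C)C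
F5 | step 15 | (3aR,4S,6E,10E,11aS)-6-(bromomethyl)-10-[(tert-butyldimethylsilyloxy)methyl]-3-methylidene-2-oxo-2,3,3a,4,5,8,9,11a-octahydrocyclodeca[b]furan-4-yl 3-methylbutanoate | C=C1C(=O)O[C@H]2/C=C(/CO[Si](C)(C)C(C)(C)C)CC/C=C(/CBr)C[C@H](OC(=O)CC(C)C)[C@@H]12
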